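**Assumption:** the target has no stereocentre and no stereogenic axis (each biaryl carries one symmetric 2,4,6-trihydroxyphenyl ring), so it is achiral and no stereocontrol is needed; 1,3-difluoro-5-methoxy-2-nitrobenzene is taken as a catalogue building block.

**Retrosynthetic overview**
1. Target ⇐ cleavage of all 24 methyl ethers of its permethyl ether. No ring is built de novo: all ten benzene rings come from commercial arenes.
2. Ring lettering: A = 3,5-dihydroxyphenoxy; B and D = the two 1,2,3-tris(aryloxy)-5-hydroxybenzene rings; C = the 2,6-dihydroxy-1,4-phenylenedioxy ring between them. The two central ethers (A–O–B and C–O–D) ⇐ Pd-catalysed denitrative etherification of a 2,6-bis(aryloxy)-4-methoxynitrobenzene with a phenol (new reaction).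
3. The four flanking ethers of rings B and D ⇐ SNAr on 1,3-difluoro-5-methoxy-2-nitrobenzene; the nitro group first activates the fluorides and then serves as the leaving group.
4. Ring C ⇐ syringaldehyde: its hindered OH is the SNAr nucleophile, and its CHO becomes the second phenol by Baeyer–Villiger/Dakin oxidation.
5. The three biaryl units ⇐ one hexamethoxybiphenyl-3-ol, from Ullmann homocoupling of 2-iodo-1,3,5-trimethoxybenzene and one-pot lithiation–borylation–oxidation. Assembly order: biaryl phenol → ring D core and ring B/C core → ring A → ring C phenol → union of the two halves → deprotection.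

Abbreviation used in names: HMB = 2,2',4,4',6,6'-hexamethoxy-[1,1'-biphenyl]-3-yl.

**Route**

Step 1
Reactants: 1 2-iodo-1,3,5-trimethoxybenzene (2 equiv)
Product: 2 2,2',4,4',6,6'-hexamethoxy-1,1'-biphenyl
Conditions: Cu powder (activated), DMF, 150 °C
Reagents that add atoms: none
Why: Classical Ullmann reductive homocoupling of a di-ortho-methoxy aryl iodide on copper gives the tetra-ortho-substituted biaryl, and no stereo-element arises because both rings are symmetric.

Step 2
Reactants: 2 2,2',4,4',6,6'-hexamethoxy-1,1'-biphenyl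
Product: 5 2,2',4,4',6,6'-hexamethoxybiphenyl-3-ol (HMB-OH), via aryllithium 3 (not isolated), via dimethyl arylboronate 4 (not isolated)
Conditions: n-BuLi (0.9 equiv), TMEDA, THF, 0 °C; B(OMe)3, −78 °C to rt; 30% aq. H2O2, AcOH, 0 °C to rt
Reagents that add atoms: hydrogen peroxide, OO (gives the phenol oxygen); n-butyllithium, [Li]CCCC, and trimethyl borate, COB(OC)OC (atoms kept only in intermediates 3 and 4)
Why: Directed ortho-lithiation at one of the four equivalent C–H positions flanked by two methoxy groups, then borylation and peroxide oxidation (1,2-aryl shift from boron to oxygen) installs a single phenol; sub-stoichiometric base limits double hydroxylation and unreacted 2 is recovered by base extraction.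

Step 3
Reactants: 6 1,3-difluoro-5-methoxy-2-nitrobenzene; 5 HMB-OH (2.2 equiv)
Product: 7 5-methoxy-2-nitro-1,3-bis(HMB-oxy)benzene
Conditions: Cs2CO3, DMSO, 60 then 110 °C
Reagents that add atoms: none
Why: Twofold nucleophilic aromatic substitution (SNAr) of the two fluorides ortho to the nitro group by the phenoxide of 5; the para methoxy group is not a competitive leaving group.

Step 4
Reactants: 6 1,3-difluoro-5-methoxy-2-nitrobenzene (1.05 equiv); 5 HMB-OH (1 equiv); 8 syringaldehyde (4-hydroxy-3,5-dimethoxybenzaldehyde, 2 equiv)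
Product: 10 4-[3-(HMB-oxy)-5-methoxy-2-nitrophenoxy]-3,5-dimethoxybenzaldehyde, via fluoro nitro ether 9 (not isolated)
Conditions: 6 + 5, Cs2CO3, DMSO, 40 °C; then 8, 120 °C
Reagents that add atoms: none
Why: Temperature-staged SNAr in which the first fluoride goes at 40 °C and the deactivated mono-ether 9 only reacts at 120 °C with the cheap, hindered phenoxide of syringaldehyde used in excess.

Step 5
Reactants: 10 4-[3-(HMB-oxy)-5-methoxy-2-nitrophenoxy]-3,5-dimethoxybenzaldehyde; 11 3,5-dimethoxyphenol (2 equiv)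
Product: 12 4-[2-(3,5-dimethoxyphenoxy)-3-(HMB-oxy)-5-methoxyphenoxy]-3,5-dimethoxybenzaldehyde
Conditions: Pd(acac)2 (10 mol %), BrettPhos (20 mol %), K3PO4, 1,4-dioxane, 130 °C
Reagents that add atoms: none
Why: Proposed new method: Pd-catalysed denitrative C–O cross-coupling on a 2,6-bis(aryloxy)-4-methoxynitroarene, a hindered electron-rich substrate class on which nitro-group coupling has not been shown; zerovalent palladium bearing BrettPhos inserts into the Ar–NO2 bond (the two ortho aryloxy groups already hold the nitro group out of the ring plane, so the twist needed for oxidative addition costs little), nitrite is exchanged for the phenoxide of 11 at divalent palladium, and C–O reductive elimination is driven by the 2,6-disubstituted aryl ligand, while cyclisation to a dibenzofuran by C–H arylation is blocked because both flanking aryloxy rings carry methoxy groups at every ortho position; the closest known reaction type is the Pd/BrettPhos denitrative Suzuki–Miyaura and Buchwald–Hartwig coupling of simple nitroarenes, together with Pd-catalysed diaryl ether formation from aryl halides.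

Step 6
Reactants: 12 4-[2-(3,5-dimethoxyphenoxy)-3-(HMB-oxy)-5-methoxyphenoxy]-3,5-dimethoxybenzaldehyde
Product: 14 4-[2-(3,5-dimethoxyphenoxy)-3-(HMB-oxy)-5-methoxyphenoxy]-3,5-dimethoxyphenol, via aryl formate 13 (not isolated)
Conditions: mCPBA, CH2Cl2, 0 °C to rt; then K2CO3 (cat.), MeOH, rt
Reagents that add atoms: mCPBA (3-chloroperbenzoic acid), O=C(OO)c1cccc(Cl)c1
Why: Baeyer–Villiger (Dakin-type) oxidation in which the electron-rich 4-aryloxy-3,5-dimethoxyphenyl group migrates to oxygen, and the resulting aryl formate is cleaved by methanolysis to the phenol.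

Step 7
Reactants: 7 5-methoxy-2-nitro-1,3-bis(HMB-oxy)benzene (1.3 equiv); 14 4-[2-(3,5-dimethoxyphenoxy)-3-(HMB-oxy)-5-methoxyphenoxy]-3,5-dimethoxyphenol
Product: 15 tetracosa-O-methyl ether of the target (all 24 hydroxyl groups as OMe)
Conditions: Pd(acac)2 (10 mol %), BrettPhos (20 mol %), K3PO4, 1,4-dioxane, 130 °C
Reagents that add atoms: none
Why: Proposed new method: the same Pd-catalysed denitrative C–O coupling as in step 5, now joining the two halves; zerovalent palladium–BrettPhos inserts into the pre-twisted Ar–NO2 bond of 7, the unhindered electron-rich phenoxide of 14 replaces nitrite at divalent palladium, and sterically accelerated C–O reductive elimination gives the ring C–O–ring D ether, with dibenzofuran formation again blocked by the fully ortho-substituted flanking rings; the closest known reaction type is the Pd/BrettPhos denitrative cross-coupling of simple nitroarenes.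

Step 8
Reactants: 15 tetracosa-O-methyl ether of the target
Product: 16 CNP0294555.0 (target)
Conditions: BBr3 (excess), CH2Cl2, −78 °C to rt; MeOH then H2O, under Ar
Reagents that add atoms: none
Why: Lewis-acid ether cleavage in which BBr3 removes all 24 methyl groups by bromide attack at methyl while the diaryl ether and biaryl bonds are inert; the product has no stereocentre or stereogenic axis.

**Compound list**
1 | 2-iodo-1,3,5-trimethoxybenzene | COc1cc(OC)c(I)c(OC)c1 | starting material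
2 | 2,2',4,4',6,6'-hexamethoxy-1,1'-biphenyl | COc1cc(OC)cc(OC)c1-c1c(OC)cc(OC)cc1OC | intermediate
3 | (2,2',4,4',6,6'-hexamethoxybiphenyl-3-yl)lithium | [Li]c1c(OC)cc(OC)c(-c2c(OC)cc(OC)cc2OC)c1OC | intermediate
4 | dimethyl (2,2',4,4',6,6'-hexamethoxybiphenyl-3-yl)boronate | COB(OC)c1c(OC)cc(OC)c(-c2c(OC)cc(OC)cc2OC)c1OC | intermediate
5 | 2,2',4,4',6,6'-hexamethoxybiphenyl-3-ol (HMB-OH) | Oc1c(OC)cc(OC)c(-c2c(OC)cc(OC)cc2OC)c1OC | intermediate
6 | 1,3-difluoro-5-methoxy-2-nitrobenzene | COc1cc(F)c([N+](=O)[O-])c(F)c1 | starting material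
7 | 5-methoxy-2-nitro-1,3-bis(HMB-oxy)benzene | COc1cc(Oc2c(OC)cc(OC)c(-c3c(OC)cc(OC)cc3OC)c2OC)c([N+](=O)[O-])c(Oc2c(OC)cc(OC)c(-c3c(OC)cc(OC)cc3OC)c2OC)c1 | intermediate
8 | syringaldehyde (4-hydroxy-3,5-dimethoxybenzaldehyde) | COc1cc(C=O)cc(OC)c1O | starting material
9 | 3-(3-fluoro-5-methoxy-2-nitrophenoxy)-2,2',4,4',6,6'-hexamethoxybiphenyl | COc1cc(F)c([N+](=O)[O-])c(Oc2c(OC)cc(OC)c(-c3c(OC)cc(OC)cc3OC)c2OC)c1 | intermediate
10 | 4-[3-(HMB-oxy)-5-methoxy-2-nitrophenoxy]-3,5-dimethoxybenzaldehyde | COc1cc(Oc2c(OC)cc(C=O)cc2OC)c([N+](=O)[O-])c(Oc2c(OC)cc(OC)c(-c3c(OC)cc(OC)cc3OC)c2OC)c1 | intermediate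
11 | 3,5-dimethoxyphenol | COc1cc(O)cc(OC)c1 | starting material
12 | 4-[2-(3,5-dimethoxyphenoxy)-3-(HMB-oxy)-5-methoxyphenoxy]-3,5-dimethoxybenzaldehyde | COc1cc(Oc2c(OC)cc(C=O)cc2OC)c(Oc2cc(OC)cc(OC)c2)c(Oc2c(OC)cc(OC)c(-c3c(OC)cc(OC)cc3OC)c2OC)c1 | intermediate
13 | 4-[2-(3,5-dimethoxyphenoxy)-3-(HMB-oxy)-5-methoxyphenoxy]-3,5-dimethoxyphenyl formate | COc1cc(Oc2c(OC)cc(OC=O)cc2OC)c(Oc2cc(OC)cc(OC)c2)c(Oc2c(OC)cc(OC)c(-c3c(OC)cc(OC)cc3OC)c2OC)c1 | intermediate
14 | 4-[2-(3,5-dimethoxyphenoxy)-3-(HMB-oxy)-5-methoxyphenoxy]-3,5-dimethoxyphenol | COc1cc(Oc2c(OC)cc(O)cc2OC)c(Oc2cc(OC)cc(OC)c2)c(Oc2c(OC)cc(OC)c(-c3c(OC)cc(OC)cc3OC)c2OC)c1 | intermediate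
15 | tetracosa-O-methyl ether of the target | COc1cc(OC)cc(Oc2c(Oc3c(OC)cc(Oc4c(Oc5c(OC)cc(OC)c(-c6c(OC)cc(OC)cc6OC)c5OC)cc(OC)cc4Oc4c(OC)cc(OC)c(-c5c(OC)cc(OC)cc5OC)c4OC)cc3OC)cc(OC)cc2Oc2c(OC)cc(OC)c(-c3c(OC)cc(OC)cc3OC)c2OC)c1 | intermediate
16 | CNP0294555.0: 4-(3,5-dihydroxyphenoxy)-3-[(2,2',4,4',6,6'-hexahydroxybiphenyl-3-yl)oxy]-5-{4-[2,6-bis((2,2',4,4',6,6'-hexahydroxybiphenyl-3-yl)oxy)-4-hydroxyphenoxy]-2,6-dihydroxyphenoxy}phenol | Oc1cc(O)cc(Oc2c(Oc3c(O)cc(Oc4c(Oc5c(O)cc(O)c(-c6c(O)cc(O)cc6O)c5O)cc(O)cc4Oc4c(O)cc(O)c(-c5c(O)cc(O)cc5O)c4O)cc3O)cc(O)cc2Oc2c(O)cc(O)c(-c3c(O)cc(O)cc3O)c2O)c1 | target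

**Totals**
Total step count: 8.
Longest linear sequence: 7 steps (steps 1, 2, 4, 5, 6, 7, 8; 1 → 2 → 5 → 10 → 12 → 14 → 15 → 16).

**Three steps most likely to fail**

Step 7 (new denitrative etherification, union of the halves). Risks are slow insertion into the electron-rich, doubly flanked Ar–NO2 bond, catalyst inhibition by nitrite, and a near 1:1 coupling of two large partners. Fallback with known chemistry, setting out from 7 and returning at 15: reduce the nitro group with Fe powder and NH4Cl in EtOH/H2O at 70 °C to the aniline 4-methoxy-2,6-bis(HMB-oxy)aniline F4. Diazotise with NaNO2 and p-TsOH in MeCN/H2O at 10 °C to the arenediazonium tosylate 4-methoxy-2,6-bis(HMB-oxy)benzenediazonium 4-methylbenzenesulfonate F5, and treat it in the same flask with KI to give the aryl iodide 2-iodo-5-methoxy-1,3-bis(HMB-oxy)benzene F6 (Sandmeyer-type iodination). Couple F6 with phenol 14 by ligand-accelerated Ullmann ether synthesis (CuI, picolinic acid, K3PO4, DMSO, 100 °C), a system established for di-ortho-substituted aryl iodides, to reach 15.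

Step 5 (first use of the new denitrative etherification). Risks are the same oxidative-addition problem, exchange of the formyl-syringyloxy group ortho to the nitro group by the phenoxide of 11, C- instead of O-arylation of 11, and the bystander aldehyde at 130 °C. Fallback with known chemistry, setting out from 10 and returning at 12: reduce with Fe powder and NH4Cl (EtOH/H2O, 70 °C; the aldehyde is untouched) to the aniline 4-[2-amino-3-(HMB-oxy)-5-methoxyphenoxy]-3,5-dimethoxybenzaldehyde F1, used crude. Diazotise (NaNO2, p-TsOH, MeCN/H2O, 10 °C) to the diazonium tosylate 2-(4-formyl-2,6-dimethoxyphenoxy)-6-(HMB-oxy)-4-methoxybenzenediazonium 4-methylbenzenesulfonate F2, and add KI to give the aryl iodide 4-[3-(HMB-oxy)-2-iodo-5-methoxyphenoxy]-3,5-dimethoxybenzaldehyde F3. Ullmann etherification of F3 with 11 (CuI, picolinic acid, K3PO4, DMSO, 100 °C) gives 12.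

Step 8 (cleavage of 24 methyl ethers). Risks are incomplete demethylation, precipitation of partly cleaved borates, and air oxidation of the free polyphenol during purification. Fallback by capture and release, setting out from 15 and returning at 16: after the BBr3 treatment and methanol quench, acetylate the crude polyphenol directly (Ac2O, pyridine, DMAP, rt) to the stable tetracosaacetate of the target F7. Purify F7 on silica; under-demethylated congeners separate there and can be re-submitted. Then release the target under argon by catalytic NaOMe in MeOH at 0 °C, neutralising with acidic ion-exchange resin, to give 16.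

**Further compounds**
F1 | step 5 | 4-[2-amino-3-(HMB-oxy)-5-methoxyphenoxy]-3,5-dimethoxybenzaldehyde | COc1cc(Oc2c(OC)cc(C=O)cc2OC)c(N)c(Oc2c(OC)cc(OC)c(-c3c(OC)cc(OC)cc3OC)c2OC)c1
F2 | step 5 | 2-(4-formyl-2,6-dimethoxyphenoxy)-6-(HMB-oxy)-4-methoxybenzenediazonium 4-methylbenzenesulfonate | COc1cc(Oc2c(OC)cc(C=O)cc2OC)c([N+]#N)c(Oc2c(OC)cc(OC)c(-c3c(OC)cc(OC)cc3OC)c2OC)c1.Cc1ccc(S(=O)(=O)[O-])cc1
F3 | step 5 | 4-[3-(HMB-oxy)-2-iodo-5-methoxyphenoxy]-3,5-dimethoxybenzaldehyde | COc1cc(Oc2c(OC)cc(C=O)cc2OC)c(I)c(Oc2c(OC)cc(OC)c(-c3c(OC)cc(OC)cc3OC)c2OC)c1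
F4 | step 7 | 4-methoxy-2,6-bis(HMB-oxy)aniline | COc1cc(Oc2c(OC)cc(OC)c(-c3c(OC)cc(OC)cc3OC)c2OC)c(N)c(Oc2c(OC)cc(OC)c(-c3c(OC)cc(OC)cc3OC)c2OC)c1
F5 | step 7 | 4-methoxy-2,6-bis(HMB-oxy)benzenediazonium 4-methylbenzenesulfonate | COc1cc(Oc2c(OC)cc(OC)c(-c3c(OC)cc(OC)cc3OC)c2OC)c([N+]#N)c(Oc2c(OC)cc(OC)c(-c3c(OC)cc(OC)cc3OC)c2OC)c1.Cc1ccc(S(=O)(=O)[O-])cc1
F6 | step 7 | 2-iodo-5-methoxy-1,3-bis(HMB-oxy)benzene | COc1cc(Oc2c(OC)cc(OC)c(-c3c(OC)cc(OC)cc3OC)c2OC)c(I)c(Oc2c(OC)cc(OC)c(-c3c(OC)cc(OC)cc3OC)c2OC)c1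
F7 | step 8 | tetracosa-O-acetate of the target | CC(=O)Oc1cc(OC(C)=O)cc(Oc2c(Oc3c(OC(C)=O)cc(Oc4c(Oc5c(OC(C)=O)cc(OC(C)=O)c(-c6c(OC(C)=O)cc(OC(C)=O)cc6OC(C)=O)c5OC(C)=O)cc(OC(C)=O)cc4Oc4c(OC(C)=O)cc(OC(C)=O)c(-c5c(OC(C)=O)cc(OC(C)=O)cc5OC(C)=O)c4OC(C)=O)cc3OC(C)=O)cc(OC(C)=O)cc2Oc2c(OC(C)=O)cc(OC(C)=O)c(-c3c(OC(C)=O)cc(OC(C)=O)cc3OC(C)=O)c2OC(C)=O)c1
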